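The route rests on cutting the side-chain bond C2'–C3'. The lone stereocentre C2' bears an acetate and lies between two near-identical methylenes (benzylic C1' on the benzene ring, chain C3'), so its own acetoxy oxygen is used as the handle. A racemic 1-bromoalkyl acetate, made from an arylacetaldehyde and acetyl bromide, is coupled with tridecylzinc bromide under a chiral nickel bis(oxazoline) catalyst. This one operation forges C2'–C3', brings in the whole C13 chain and fixes (R)-C2' with both acetates of the target already present. The precursor is a 2-aryl-1-bromoethyl acetate whose ring carries the C2 acetate, the C3 methoxy group and a benzyl ether on the C5 oxygen.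

Key step: step 9

Locants: ring carbon C1 bears the side chain, C2 the acetate, C3 the methoxy group, C5 the free hydroxyl; the side chain runs C1' (benzylic) to C15'. The target is (R) at C2' (priorities OAc > CH2Ar > CH2-alkyl > H).

Assumption (chemistry): the small C2' acetate is taken to steer the nickel catalyst as larger carboxylates do, and the ligand antipode that gives (R) is fixed in a pilot coupling checked by chiral HPLC.

Step 1
Reactants: 1 vanillin; 2 allyl bromide
Product: 3 4-(allyloxy)-3-methoxybenzaldehyde
Conditions: K2CO3, DMF, rt
Reagents that add atoms: allyl bromide (2), C=CCBr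
Why: Williamson etherification of the phenoxide with a reactive primary allylic bromide, the aldehyde being a spectator.

Step 2
Reactants: 3 4-(allyloxy)-3-methoxybenzaldehyde
Product: 5 4-(allyloxy)-3-methoxyphenol, via aryl formate 4 (not isolated)
Conditions: mCPBA (1.2 equiv), CH2Cl2, 0 °C → rt; aq NaHCO3 wash; K2CO3 (cat.), MeOH, rt
Reagents that add atoms: mCPBA, O=C(OO)c1cccc(Cl)c1
Why: Baeyer–Villiger (Dakin-type) oxidation in which the electron-rich aryl group migrates to give the formate, which is methanolysed without purification, while the monosubstituted allyl alkene should epoxidise far more slowly than the aldehyde reacts.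

Step 3
Reactants: 5 4-(allyloxy)-3-methoxyphenol; 6 benzyl bromide
Product: 7 1-(allyloxy)-4-(benzyloxy)-2-methoxybenzene
Conditions: K2CO3, DMF, rt
Reagents that add atoms: benzyl bromide (6), BrCc1ccccc1
Why: Williamson etherification installs a benzyl group that tolerates the later thermal, oxidative and organozinc steps and can be removed at the end under neutral conditions.

Step 4
Reactants: 7 1-(allyloxy)-4-(benzyloxy)-2-methoxybenzene
Product: 9 2-allyl-4-(benzyloxy)-6-methoxyphenol, via Claisen dienone 8 (not isolated)
Conditions: PhNEt2, 190 °C, argon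
Reagents that add atoms: none
Why: Aromatic Claisen [3,3] rearrangement delivers the allyl group to the one ortho carbon that bears hydrogen (the other ortho carbon carries OMe and the para carbon carries OBn), and the dienone then tautomerises to the phenol.

Step 5
Reactants: 9 2-allyl-4-(benzyloxy)-6-methoxyphenol
Product: 10 2-allyl-4-(benzyloxy)-6-methoxyphenyl acetate
Conditions: Ac2O, pyridine, DMAP (cat.), CH2Cl2, rt
Reagents that add atoms: acetic anhydride, CC(=O)OC(C)=O
Why: DMAP-catalysed acylation of the flanked phenol puts the C2 acetate of the target in place before the side chain is built.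

Step 6
Reactants: 10 2-allyl-4-(benzyloxy)-6-methoxyphenyl acetate
Product: 12 2-[2-acetoxy-5-(benzyloxy)-3-methoxyphenyl]acetaldehyde, via secondary ozonide 11 (not isolated)
Conditions: O3, CH2Cl2, −78 °C (Sudan Red 7B end point); PPh3, −78 °C → rt; short silica plug, used at once
Reagents that add atoms: ozone, [O-][O+]=O
Why: Ozonolysis with reductive work-up (Criegee pathway) cleaves the terminal alkene much faster than ozone attacks the arene or the benzyl ether when the end point is signalled by the dye.

Step 7
Reactants: 12 2-[2-acetoxy-5-(benzyloxy)-3-methoxyphenyl]acetaldehyde; 13 acetyl bromide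
Product: 14 rac-2-[2-acetoxy-5-(benzyloxy)-3-methoxyphenyl]-1-bromoethyl acetate
Conditions: AcBr (1.1 equiv), ZnBr2 (2 mol %), CH2Cl2, −20 → 0 °C; volatiles removed, crude used directly under argon
Reagents that add atoms: acetyl bromide (13), CC(Br)=O
Why: Lewis-acid-catalysed addition of an acyl bromide across the aldehyde C=O (1-haloalkyl ester formation) gives the racemic geminal bromo acetate, while low temperature and a trace of ZnBr2 should spare the aryl benzyl ether and the aryl acetate.

Step 8
Reactants: 15 1-bromotridecane
Product: 16 tridecylzinc bromide (titrated solution in DMA)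
Conditions: Zn dust (1.5 equiv), I2 (5 mol %), DMA, 70 °C
Reagents that add atoms: zinc, [Zn]
Why: Direct insertion of iodine-activated zinc into a primary alkyl bromide in a polar amide solvent is a standard way to make alkylzinc bromides for Negishi coupling.

Step 9
Reactants: 14 rac-2-[2-acetoxy-5-(benzyloxy)-3-methoxyphenyl]-1-bromoethyl acetate; 16 tridecylzinc bromide
Product: 17 (R)-1-[2-acetoxy-5-(benzyloxy)-3-methoxyphenyl]pentadecan-2-yl acetate
Conditions: NiBr2(glyme) (10 mol %), chiral bis(oxazoline) L* (12 mol %; 2,2'-(propane-2,2-diyl)bis(4-phenyl-4,5-dihydrooxazole), antipode chosen for R), 16 (1.5 equiv), THF/DMA, −10 → 0 °C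
Reagents that add atoms: tridecylzinc bromide (16), CCCCCCCCCCCCC[Zn]Br
Why: Transmetalation from 16 gives a bis(oxazoline)-bound alkylnickel species that abstracts bromine from either enantiomer of 14 to give one planar α-acetoxyalkyl radical at C2', which recombines with nickel and leaves by reductive elimination with the new C2'–C3' bond. The closest known reaction type is the nickel-catalysed enantioconvergent Negishi alkyl–alkyl coupling of racemic 1-haloalkyl carboxylates with alkylzinc halides. No ring is closed. The C2' configuration is set under catalyst control: the acetoxy carbonyl binds nickel, so the ligand distinguishes the ester substituent from the two methylene arms, and the ligand antipode is selected to give (R). The step needs enantioselectivity and chemoselectivity for the C2'–Br bond; the latter is secured because only this α-oxygenated bromide is activated for halogen abstraction, while the aryl acetate, the aryl ethers and the benzyl ether are inert to an alkylzinc halide at 0 °C. Low temperature and the chelating ester should hold back β-hydride loss toward the enol acetate.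

Step 10
Reactants: 17 (R)-1-[2-acetoxy-5-(benzyloxy)-3-methoxyphenyl]pentadecan-2-yl acetate
Product: 18 (R)-1-(2-acetoxy-5-hydroxy-3-methoxyphenyl)pentadecan-2-yl acetate
Conditions: H2 (1 atm), 10% Pd/C, EtOAc, rt
Reagents that add atoms: none
Why: Hydrogenolysis of the benzyl aryl ether over Pd/C under neutral conditions in a non-nucleophilic solvent leaves both acetates, the methyl ether and the non-benzylic C2' stereocentre untouched.

Compound list
1 | vanillin (4-hydroxy-3-methoxybenzaldehyde) | COc1cc(C=O)ccc1O | starting material
2 | allyl bromide | C=CCBr | starting material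
3 | 4-(allyloxy)-3-methoxybenzaldehyde | C=CCOc1ccc(C=O)cc1OC | intermediate
4 | 4-(allyloxy)-3-methoxyphenyl formate (aryl formate) | C=CCOc1ccc(OC=O)cc1OC | intermediate
5 | 4-(allyloxy)-3-methoxyphenol | C=CCOc1ccc(O)cc1OC | intermediate
6 | benzyl bromide | BrCc1ccccc1 | starting material
7 | 1-(allyloxy)-4-(benzyloxy)-2-methoxybenzene | C=CCOc1ccc(OCc2ccccc2)cc1OC | intermediate
8 | 6-allyl-4-(benzyloxy)-2-methoxycyclohexa-2,4-dien-1-one (Claisen dienone, racemic) | C=CCC1C=C(OCc2ccccc2)C=C(OC)C1=O | intermediate
9 | 2-allyl-4-(benzyloxy)-6-methoxyphenol | C=CCc1cc(OCc2ccccc2)cc(OC)c1O | intermediate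
10 | 2-allyl-4-(benzyloxy)-6-methoxyphenyl acetate | C=CCc1cc(OCc2ccccc2)cc(OC)c1OC(C)=O | intermediate
11 | 4-(benzyloxy)-2-methoxy-6-[(1,2,4-trioxolan-3-yl)methyl]phenyl acetate (secondary ozonide, racemic) | CC(=O)Oc1c(CC2OCOO2)cc(OCc2ccccc2)cc1OC | intermediate
12 | 2-[2-acetoxy-5-(benzyloxy)-3-methoxyphenyl]acetaldehyde | CC(=O)Oc1c(CC=O)cc(OCc2ccccc2)cc1OC | intermediate
13 | acetyl bromide | CC(Br)=O | starting material
14 | rac-2-[2-acetoxy-5-(benzyloxy)-3-methoxyphenyl]-1-bromoethyl acetate | CC(=O)OC(Br)Cc1cc(OCc2ccccc2)cc(OC)c1OC(C)=O | intermediate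
15 | 1-bromotridecane | CCCCCCCCCCCCCBr | starting material
16 | tridecylzinc bromide | CCCCCCCCCCCCC[Zn]Br | intermediate
17 | (R)-1-[2-acetoxy-5-(benzyloxy)-3-methoxyphenyl]pentadecan-2-yl acetate | CCCCCCCCCCCCC[C@H](Cc1cc(OCc2ccccc2)cc(OC)c1OC(C)=O)OC(C)=O | intermediate
18 | (R)-1-(2-acetoxy-5-hydroxy-3-methoxyphenyl)pentadecan-2-yl acetate | CCCCCCCCCCCCC[C@H](Cc1cc(O)cc(OC)c1OC(C)=O)OC(C)=O | target

Total step count: 10 (nine in the main line and one for the organozinc reagent).
Longest linear sequence: 9 steps (steps 1 to 7, then 9 and 10); step 8 is a one-step side branch.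

Steps most likely to fail

Step 9. Enantioinduction may be too weak when the directing ester is only an acetate, and the labile bromide may lose HBr or be reduced before the radical is captured. The fallback sets the stereocentre by reagent-controlled allylation and builds the chain by metathesis. It sets out from aldehyde 12. Brown allylation with B-allyldiisopinocampheylborane (antipode chosen for the (R)-carbinol; Et2O, −78 °C, ethanolamine work-up to spare the aryl acetate) should give 2-[(2R)-2-hydroxypent-4-en-1-yl]-4-(benzyloxy)-6-methoxyphenyl acetate F1. Acetylation (Ac2O, pyridine, DMAP) gives (2R)-1-[2-acetoxy-5-(benzyloxy)-3-methoxyphenyl]pent-4-en-2-yl acetate F2; any acetyl shift between the two oxygens in F1 is levelled here. Cross-metathesis with 1-dodecene (second-generation Grubbs catalyst, CH2Cl2, 40 °C) gives (2R)-1-[2-acetoxy-5-(benzyloxy)-3-methoxyphenyl]pentadec-4-en-2-yl acetate F3 as an E/Z mixture. Hydrogenation over Pd/C in EtOAc saturates the alkene and removes the benzyl group in the same operation, so the fallback comes back to the route at target 18.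

Step 7. Acetyl bromide with the Lewis acid may cleave the benzyl ether, the enolisable aldehyde may be diverted to its enol acetate, and the product may hydrolyse on handling. The fallback introduces bromide by exchange instead of addition. It sets out from aldehyde 12. Ac2O with Bi(OTf)3 (0.1–1 mol %) in MeCN at 0 °C should give the geminal diacetate 2-[2-acetoxy-5-(benzyloxy)-3-methoxyphenyl]ethane-1,1-diyl diacetate F4, a stable, storable compound. Me3SiBr in CH2Cl2 at 0 °C then exchanges one acetate for bromide, and the fallback rejoins the route at 14.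

Step 6. Ozone may over-oxidise the electron-rich ring or the benzylic CH2 of the benzyl ether, and the arylacetaldehyde may decay by aldol condensation while the phosphine oxide is removed. The fallback cleaves the alkene in two stages without ozone. It sets out from alkene 10. Upjohn dihydroxylation (K2OsO4·2H2O cat., NMO, acetone/H2O, rt) should give rac-2-(2,3-dihydroxypropyl)-4-(benzyloxy)-6-methoxyphenyl acetate F5. Glycol cleavage with NaIO4 on silica gel in CH2Cl2 then delivers aldehyde 12 after filtration alone, where the route is rejoined.

Further compounds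
F1 | step 9 | 2-[(2R)-2-hydroxypent-4-en-1-yl]-4-(benzyloxy)-6-methoxyphenyl acetate | C=CC[C@H](Cc1cc(OCc2ccccc2)cc(OC)c1OC(C)=O)O
F2 | step 9 | (2R)-1-[2-acetoxy-5-(benzyloxy)-3-methoxyphenyl]pent-4-en-2-yl acetate | C=CC[C@H](Cc1cc(OCc2ccccc2)cc(OC)c1OC(C)=O)OC(C)=O
F3 | step 9 | (2R)-1-[2-acetoxy-5-(benzyloxy)-3-methoxyphenyl]pentadec-4-en-2-yl acetate (E/Z mixture) | CCCCCCCCCCC=CC[C@H](Cc1cc(OCc2ccccc2)cc(OC)c1OC(C)=O)OC(C)=O
F4 | step 7 | 2-[2-acetoxy-5-(benzyloxy)-3-methoxyphenyl]ethane-1,1-diyl diacetate | CC(=O)OC(Cc1cc(OCc2ccccc2)cc(OC)c1OC(C)=O)OC(C)=O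
F5 | step 6 | rac-2-(2,3-dihydroxypropyl)-4-(benzyloxy)-6-methoxyphenyl acetate | CC(=O)Oc1c(CC(O)CO)cc(OCc2ccccc2)cc1OC
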